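**Strategy.** The fully substituted central benzene ring (C1 OMe, C2 H, C3 OH, C4 and C6 4-hydroxybenzyl, C5 phenethyl) is disconnected at C5–C6. Read as an open chain, ring atoms C6, C1, C2, C3 and C4 with the two benzylic arms are the carbons of a 1,7-diarylheptane-3,5-dione (C1 and C3 its carbonyl carbons), and C5 derives from the aldehyde carbon of 3-phenylpropanal. The precursor is an acyclic 3-oxido-5-methoxy hexatriene, C5=C4–C3(O)=C2–C1(OMe)=C6, generated as its potassium enolate from a cross-conjugated β-methoxy dienone. One 6π-electrocyclisation forms C5–C6 and the carbocycle with the two oxygens already differentiated. Silylation and dehydrogenation then give the arene.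

Key step: step 5

Remark: ring atoms are numbered as above and acyclic names use nonane locants. By the CIP rules the triene geometry that can close is (3E,5E,7Z): the carbon chain is cis about the central C5=C6 enol(ate) bond although its descriptor is E, and both terminal substituents point outwards. Enolisation of the dienone cannot be relied on to give this central geometry in a configurationally fixed silyl ether, so the C3 oxygen is carried through ring closure as the potassium enolate and silylated only afterwards.

**Step 1**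
Reactants: 1 acetylacetone (pentane-2,4-dione); 2 4-(benzyloxy)benzyl chloride (2 equiv)
Product: 4 1,7-bis[4-(benzyloxy)phenyl]heptane-3,5-dione, via monoalkylated dione enolate 3 (not isolated)
Conditions: LiN(iPr)2 (2.0 equiv), THF, 0 °C; 2 (1.0 equiv); LiN(iPr)2 (1.0 equiv); 2 (1.0 equiv), 0 °C → rt; aq HCl
Reagents that add atoms: none
Why: Hauser-type γ-alkylation of a 1,3-diketone dianion: the terminal carbanion is the most nucleophilic site, so each SN2 benzylation occurs at a methyl carbon, and after the first alkylation a further equivalent of amide regenerates a dianion at the remaining methyl in preference to the more hindered methylene.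

**Step 2**
Reactants: 4 1,7-bis[4-(benzyloxy)phenyl]heptane-3,5-dione
Product: 5 (4E)-1,7-bis[4-(benzyloxy)phenyl]-5-methoxyhept-4-en-3-one
Conditions: HC(OMe)3, MeOH, p-TsOH (cat.), rt → 50 °C; Et3N quench
Reagents that add atoms: trimethyl orthoformate, COC(OC)OC
Why: Acid-catalysed enol etherification with the orthoformate as methanol donor and water scavenger; the diketone is symmetric, so only one constitutional isomer can form, and the (E) isomer (OMe anti to the acyl group) is the thermodynamic one.

**Step 3**
Reactants: 5 (4E)-1,7-bis[4-(benzyloxy)phenyl]-5-methoxyhept-4-en-3-one; 6 3-phenylpropanal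
Product: 7 (6E)-9-[4-(benzyloxy)phenyl]-4-[4-(benzyloxy)benzyl]-3-hydroxy-7-methoxy-1-phenylnon-6-en-5-one (diastereomer mixture at C3 and C4)
Conditions: LiN(iPr)2 (1.05 equiv), THF, −78 °C; 6 (1.1 equiv), −78 °C; AcOH quench
Reagents that add atoms: none
Why: Kinetic α′-deprotonation of a vinylogous ester by a lithium amide at −78 °C (Stork–Danheiser-type enolate) followed by aldol addition to the aldehyde; the two new stereocentres (C3, C4) are formed without control and both are destroyed in steps 4 and 5.

**Step 4**
Reactants: 7 (6E)-9-[4-(benzyloxy)phenyl]-4-[4-(benzyloxy)benzyl]-3-hydroxy-7-methoxy-1-phenylnon-6-en-5-one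
Product: 9 (3E,6E)-9-[4-(benzyloxy)phenyl]-4-[4-(benzyloxy)benzyl]-7-methoxy-1-phenylnona-3,6-dien-5-one, via mesylate 8 (not isolated)
Conditions: MsCl, Et3N, CH2Cl2, 0 °C; then DBU, 0 °C → rt
Reagents that add atoms: none
Why: Mesylation and base-induced E1cB elimination give the conjugated enone, the (3E) isomer being favoured because the phenethyl chain avoids the acyl group, and the non-acidic conditions avoid cyclisation of the β-hydroxy-β′-methoxy enone to a dihydropyranone.

**Step 5**
Reactants: 9 (3E,6E)-9-[4-(benzyloxy)phenyl]-4-[4-(benzyloxy)benzyl]-7-methoxy-1-phenylnona-3,6-dien-5-one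
Product: 12 tert-butyl({cis-2,4-bis[4-(benzyloxy)benzyl]-5-methoxy-3-(2-phenylethyl)cyclohexa-1,5-dien-1-yl}oxy)dimethylsilane (racemic), via potassium trienolate 10 (not isolated), via potassium cyclohexadienolate 11 (not isolated)
Conditions: KN(SiMe3)2 (1.05 equiv), 18-crown-6, THF, −78 → 45 °C; then TBSCl, −78 → 0 °C
Reagents that add atoms: tert-butyldimethylsilyl chloride, CC(C)(C)[Si](C)(C)Cl
Why: KN(SiMe3)2 removes a proton from the methylene next to the methoxy-bearing carbon (ring C6, held cis to the carbonyl in the (E)-β-methoxy enone), and the resulting 3-oxido-5-methoxy hexatriene 10 closes by a thermal, disrotatory 6π-electrocyclisation that forms C5–C6; the cross-conjugated enolate 11 is then silylated on oxygen. The closest known reaction type is the oxyanion-accelerated electrocyclisation of 3-oxido-1,3,5-hexatrienes to cyclohexadienolates, which proceeds near room temperature, and beyond that the thermal closure of siloxy trienes followed by dehydrogenation. The six-membered carbocycle is closed in a single pericyclic event through a boat-like all-carbon six-centre transition state, both termini being sp2 carbons of one π system. The two new stereocentres C5 and C6 are set cis by orbital symmetry, because both terminal substituents point outwards and rotate in opposite senses; the relationship is relative only (racemate) and both centres are erased in step 6. Two selectivities are needed: deprotonation at C6 and not at the allylic methylene of the phenethyl arm, secured by the acidifying methoxy enone and by the fact that the other dienolate could close only onto a fully substituted terminus with an inward group; and a cis carbon chain about the C3–C2 enolate bond, which deprotonation does not fix but which the crown-ether-separated oxapentadienyl anion, with partial single-bond character there, is expected to reach on warming, after which closure drains that isomer irreversibly. Keeping the oxygen anionic also keeps the dienone out of the pentadienyl-cation (Nazarov) manifold that O-silylation by a silyl triflate would open.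

**Step 6**
Reactants: 12 tert-butyl({cis-2,4-bis[4-(benzyloxy)benzyl]-5-methoxy-3-(2-phenylethyl)cyclohexa-1,5-dien-1-yl}oxy)dimethylsilane (used crude)
Product: 14 2,4-bis[4-(benzyloxy)benzyl]-5-methoxy-3-(2-phenylethyl)phenol, via aryl silyl ether 13 (not isolated)
Conditions: DDQ (1.05 equiv), PhMe, 0 °C; then Bu4NF (3 equiv), AcOH, THF, 0 °C → rt
Reagents that add atoms: none
Why: Quinone dehydrogenation: hydride abstraction from C5–H gives a cyclohexadienyl cation with its charge on the oxygen-bearing carbons C1 and C3, loss of the C6 proton aromatises and erases both stereocentres, and buffered fluoride then cleaves the aryl silyl ether while the unactivated benzyl ethers survive one equivalent of DDQ at 0 °C.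

**Step 7**
Reactants: 14 2,4-bis[4-(benzyloxy)benzyl]-5-methoxy-3-(2-phenylethyl)phenol
Product: 15 IN1158, 2,4-bis(4-hydroxybenzyl)-5-methoxy-3-(2-phenylethyl)phenol
Conditions: H2 (1 atm), 10% Pd/C, EtOAc/MeOH, rt
Reagents that add atoms: none
Why: Catalytic hydrogenolysis of the two aryl benzyl ethers over Pd/C, under which the methyl ether, the diarylmethane CH2 groups and the arenes are inert.

**Compound list**

1 | acetylacetone (pentane-2,4-dione) | CC(=O)CC(C)=O | starting material
2 | 4-(benzyloxy)benzyl chloride | ClCc1ccc(OCc2ccccc2)cc1 | starting material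
3 | 6-[4-(benzyloxy)phenyl]hexane-2,4-dione (present as its lithium enolate) | CC(=O)CC(=O)CCc1ccc(OCc2ccccc2)cc1 | intermediate
4 | 1,7-bis[4-(benzyloxy)phenyl]heptane-3,5-dione | O=C(CCc1ccc(OCc2ccccc2)cc1)CC(=O)CCc1ccc(OCc2ccccc2)cc1 | intermediate
5 | (4E)-1,7-bis[4-(benzyloxy)phenyl]-5-methoxyhept-4-en-3-one | CO/C(CCc1ccc(OCc2ccccc2)cc1)=C/C(=O)CCc1ccc(OCc2ccccc2)cc1 | intermediate
6 | 3-phenylpropanal | O=CCCc1ccccc1 | starting material
7 | (6E)-9-[4-(benzyloxy)phenyl]-4-[4-(benzyloxy)benzyl]-3-hydroxy-7-methoxy-1-phenylnon-6-en-5-one (diastereomer mixture) | CO/C(CCc1ccc(OCc2ccccc2)cc1)=C/C(=O)C(Cc1ccc(OCc2ccccc2)cc1)C(O)CCc1ccccc1 | intermediate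
8 | (6E)-9-[4-(benzyloxy)phenyl]-4-[4-(benzyloxy)benzyl]-7-methoxy-5-oxo-1-phenylnon-6-en-3-yl methanesulfonate (diastereomer mixture) | CO/C(CCc1ccc(OCc2ccccc2)cc1)=C/C(=O)C(Cc1ccc(OCc2ccccc2)cc1)C(OS(C)(=O)=O)CCc1ccccc1 | intermediate
9 | (3E,6E)-9-[4-(benzyloxy)phenyl]-4-[4-(benzyloxy)benzyl]-7-methoxy-1-phenylnona-3,6-dien-5-one | CO/C(CCc1ccc(OCc2ccccc2)cc1)=C/C(=O)/C(Cc1ccc(OCc2ccccc2)cc1)=C/CCc1ccccc1 | intermediate
10 | potassium (3E,5E,7Z)-9-[4-(benzyloxy)phenyl]-4-[4-(benzyloxy)benzyl]-7-methoxy-1-phenylnona-3,5,7-trien-5-olate (reactive geometric isomer) | C(Cc1ccccc1)/C=C(Cc1ccc(OCc2ccccc2)cc1)/C([O-])=C\C(OC)=C\Cc1ccc(OCc2ccccc2)cc1.[K+] | intermediate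
11 | potassium cis-2,4-bis[4-(benzyloxy)benzyl]-5-methoxy-3-(2-phenylethyl)cyclohexa-1,5-dien-1-olate (racemic; 3S,4R enantiomer drawn) | COC1=CC([O-])=C(Cc2ccc(OCc3ccccc3)cc2)[C@@H](CCc2ccccc2)[C@H]1Cc1ccc(OCc2ccccc2)cc1.[K+] | intermediate
12 | tert-butyl({cis-2,4-bis[4-(benzyloxy)benzyl]-5-methoxy-3-(2-phenylethyl)cyclohexa-1,5-dien-1-yl}oxy)dimethylsilane (racemic; 3S,4R enantiomer drawn) | COC1=CC(O[Si](C)(C)C(C)(C)C)=C(Cc2ccc(OCc3ccccc3)cc2)[C@@H](CCc2ccccc2)[C@H]1Cc1ccc(OCc2ccccc2)cc1 | intermediate
13 | tert-butyl{2,4-bis[4-(benzyloxy)benzyl]-5-methoxy-3-(2-phenylethyl)phenoxy}dimethylsilane | COc1cc(O[Si](C)(C)C(C)(C)C)c(Cc2ccc(OCc3ccccc3)cc2)c(CCc2ccccc2)c1Cc1ccc(OCc2ccccc2)cc1 | intermediate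
14 | 2,4-bis[4-(benzyloxy)benzyl]-5-methoxy-3-(2-phenylethyl)phenol | COc1cc(O)c(Cc2ccc(OCc3ccccc3)cc2)c(CCc2ccccc2)c1Cc1ccc(OCc2ccccc2)cc1 | intermediate
15 | IN1158, 2,4-bis(4-hydroxybenzyl)-5-methoxy-3-(2-phenylethyl)phenol | COc1cc(O)c(Cc2ccc(O)cc2)c(CCc2ccccc2)c1Cc1ccc(O)cc1 | target

**Total step count:** 7. **Longest linear sequence:** 7 steps (from acetylacetone).

**Steps most likely to fail**

1. Step 5. The trienolate may not reach the chain-cis arrangement about its central enolate bond, or may form at the other γ-methylene, so that ring closure loses out to intermolecular Michael addition or decomposition on warming. Fallback: set out from 9 and enolise it softly (TBSOTf, Et3N, CH2Cl2, −78 °C) to the neutral silyl trienol ether tert-butyl({(3E,5E,7Z)-9-[4-(benzyloxy)phenyl]-4-[4-(benzyloxy)benzyl]-7-methoxy-1-phenylnona-3,5,7-trien-5-yl}oxy)dimethylsilane F1, expected together with its central-bond isomer, the (3E,5Z,7Z) silyl trienol ether F2. Freed from ammonium salts, the mixture is heated in toluene (about 100 °C) under 405 nm irradiation with thioxanthone as triplet sensitiser, so that F2 and F1 interconvert by sensitised alkene isomerisation and F1 closes thermally. The fallback rejoins the route at 12.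

2. Step 6. The quinone may over-oxidise the electron-rich diarylmethane positions, or the silyl dienol ether may hydrolyse before hydride abstraction and stall at the cyclohexenone level. Fallback: set out from 12 and brominate the silyl enol ether (NBS, THF, −78 °C) to the α-bromo enone 6-bromo-4,6-bis[4-(benzyloxy)benzyl]-3-methoxy-5-(2-phenylethyl)cyclohex-2-en-1-one F3. Dehydrobromination with DBU and tautomerisation of the resulting cyclohexadienone give the phenol directly, rejoining the route at 14.

3. Step 1. The second alkylation may be incomplete or misplaced (at the methylene of the first arm or at the central carbon), giving mixtures that are hard to separate. Fallback: set out from 1 and condense its boron complex with commercial 4-(benzyloxy)benzaldehyde (O=Cc1ccc(OCc2ccccc2)cc1; B2O3, B(OBu)3, n-BuNH2, EtOAc, 70 °C; aq HCl), a Pabon-type curcuminoid synthesis, to (1E,6E)-1,7-bis[4-(benzyloxy)phenyl]hepta-1,6-diene-3,5-dione F4. The two conjugated alkenes are then hydrogenated over Pd/C poisoned with pyridine, which suppresses hydrogenolysis of aryl benzyl ethers, rejoining the route at 4.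

**Further compounds**

F1 | step 5 | tert-butyl({(3E,5E,7Z)-9-[4-(benzyloxy)phenyl]-4-[4-(benzyloxy)benzyl]-7-methoxy-1-phenylnona-3,5,7-trien-5-yl}oxy)dimethylsilane | C(Cc1ccccc1)/C=C(Cc1ccc(OCc2ccccc2)cc1)/C(O[Si](C)(C)C(C)(C)C)=C\C(OC)=C\Cc1ccc(OCc2ccccc2)cc1
F2 | step 5 | tert-butyl({(3E,5Z,7Z)-9-[4-(benzyloxy)phenyl]-4-[4-(benzyloxy)benzyl]-7-methoxy-1-phenylnona-3,5,7-trien-5-yl}oxy)dimethylsilane | C(Cc1ccccc1)/C=C(Cc1ccc(OCc2ccccc2)cc1)/C(O[Si](C)(C)C(C)(C)C)=C/C(OC)=C/Cc1ccc(OCc2ccccc2)cc1
F3 | step 6 | 6-bromo-4,6-bis[4-(benzyloxy)benzyl]-3-methoxy-5-(2-phenylethyl)cyclohex-2-en-1-one (diastereomer mixture) | COC1=CC(=O)C(Br)(Cc2ccc(OCc3ccccc3)cc2)C(CCc2ccccc2)C1Cc1ccc(OCc2ccccc2)cc1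
F4 | step 1 | (1E,6E)-1,7-bis[4-(benzyloxy)phenyl]hepta-1,6-diene-3,5-dione | O=C(/C=C/c1ccc(OCc2ccccc2)cc1)CC(=O)/C=C/c1ccc(OCc2ccccc2)cc1
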